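## The problem

Compound 21 is a depsidone. Ring A (a 2-aryloxy-3-formyl-4-hydroxy-6-methylbenzoyl unit) and ring B (the fully substituted benzene ring of a 2,2,5-trimethylchroman-4-one) are joined twice: by the ester from the ring A carbonyl to O-6 of the chromanone, and by the diaryl ether oxygen on C-7. A seven-membered dibenzodioxepinone therefore lies between them.

There is no stereocentre, so the whole task is regiochemistry and congestion. Ring B carries four contiguous oxygens (pyranone O-1, the free 8-hydroxyl, the ether oxygen on C-7, the ester oxygen on C-6) that must be addressed one at a time. Ring A is pentasubstituted, with the formyl group wedged between the phenol and the aryloxy carbon.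

The diaryl ether is substituted at all four ortho positions. In an open depside a hindered phenoxide must reach a hindered aryl halide while the aryl ester is exposed to base. The aryl ester (later the lactone), the salicylaldehyde and the free ring B phenol will not survive strong nucleophiles, strong base or unselective oxidants. The chromanone can open by retro-oxa-Michael reaction under forcing base.

The enabling feature is that the formyl carbon on C-3 of ring A and the hydroxyl oxygen on C-8 of ring B sit on the two carbons ortho to the diaryl ether oxygen. Joined at the benzylic oxidation level as ArCH2–OAr they form a temporary tether. Oxidative cleavage of that benzyl aryl ether gives back exactly the formyl group and the phenol.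

## Retrosynthesis

**21 from 20.** The last cut is the O–CH3 bond of the ring A methyl ether, which comes from the starting arene. It lies ortho to the formyl group, so BCl3 can remove it by chelation without touching the lactone.

**20 from 19.** The formyl carbon and O-8 are reconnected as a benzylic ether, giving the tether-bridged depsidone 19. The alternative, a late electrophilic formylation of ring A, would have to choose between two positions ortho to the phenol on a molecule with a more electron-rich ring B. The reconnection carries the carbon from the start. The forward step must oxidise one OCH2 group in the presence of two aryl methyl groups and the ketone α-methylene.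

**19 from 18 (key disconnection).** The ring A carbon–oxygen bond of the diaryl ether is cut, leaving an aryl bromide and the 7-phenol. Because of the tether the two partners remain in one ring, the ten-membered bromo depside 18, and the forward coupling is transannular.
- Cutting the ring B carbon–oxygen bond instead would need a halide on a tetraoxygenated arene.
- Closing the ester last would be a lactonisation between a di-ortho-substituted acid and a hindered phenol.
- The chosen cut pairs a bromide activated by its ortho ester with the most acidic phenol of ring B.
- One bond removes both seven-membered rings.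

**18 from 17 and 16.** The 7-hydroxyl is masked as its methoxymethyl ether (17). The O-8–CH2 bond is then cut to phenol and benzylic chloride in 16. Ring closure by SN2 at a benzylic carbon is preferred to ring closure by acyl transfer, which suffers more from double ortho substitution. The forward step needs high dilution.

**16 from 15 and 14.** In catechol 15 the 7-hydroxyl is para to the chromanone carbonyl and clearly the more acidic, so one equivalent of base and chloromethyl methyl ether distinguish it from the 8-hydroxyl. Catechol 15 comes from dimethyl ether 14. Both ring B methoxyls of 14 are flanked by two oxygen substituents and fall to BCl3. The isolated ring A methoxyl does not. The ester on O-6 is already in place, so that oxygen needs no protecting group.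

**14 from 8 and 12.** The ester is cut to phenol 12 and hydroxy acid 8. Thionyl chloride activates 8 as 13, turning the benzylic alcohol into the chloride needed later in the same operation. This is the convergent point.

**12 from 10 and 11; 10 from 9.** The chromanone is cut at the aryl–carbonyl bond and the O-1–C-2 bond to hydroquinone 10 and 3-methylbut-2-enoic acid 11. Hydroquinone 10 has one free ring carbon, so acylation has no choice, and only the neighbouring hydroxyl can close the pyranone. Hydroquinone 10 is the reduction product of quinone 9.

**8 from 7, 5, 3, 2 and 1.** Acid 8 comes from aldehyde 7 by oxidation. The hydroxymethyl carbon of 7 is traced to formyl dioxolane 5 (reduced to 6, then unmasked). Compound 5 arises from dioxolane 3 by deprotonation at the one ring hydrogen flanked by bromine and methoxy (aryllithium 4). The dioxolane is needed because an acid or ester next to the aryl methyl group would invite benzylic deprotonation. Compound 3 comes from aldehyde 2, and 2 from arene 1 by formylation para to the methoxy group. Two regiochemically distinct tools (electrophilic substitution para to oxygen, metalation between bromine and oxygen) thus place the two carbons flanking bromine.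

## Roads not taken

**Alternative 1: ring B by squarate ring expansion.** Ring B itself is cut, at the bond between the future ester-oxygen carbon and the methyl-bearing carbon. Forward, the aryloxy cyclobutenone A2 opens on heating to a dienylketene whose six-electron electrocyclisation gives the hydroquinone diaryl ether A1.
- Merits: the diaryl ether is made by addition–elimination on a squarate, not by coupling at a hindered arene, and the oxygen pattern of ring B is written by construction. In that respect it is better than the chosen plan, which must form a strained macrocycle to make the same bond.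
- Weak points: A1 still lacks the lactone (transesterification of a di-ortho-substituted methyl benzoate by a hindered phenol), the chromanone ring (hot acid on a diaryl ether hydroquinone) and the formyl group (electrophilic substitution with two candidate positions on ring A and a competing ring B). The unsymmetrical squarate must also be made from a chelated salicylate phenol.
- Comparison: the chosen plan sets against this that the formyl carbon, the chromanone and every oxygen are fixed before the rings are joined, so no late electrophilic substitution is needed.

**Alternative 2: ortho-quinone conjugate lactonisation.** The ester oxygen–ring B bond is cut. Forward, the catechol acid A4 is oxidised by Ag2O to its ortho-quinone and the carboxylic acid adds to the unsubstituted quinone carbon, giving the trihydroxy depsidone A3.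
- Merits: no protecting groups, the fourth ring B oxygen arrives in the ring-forming step, and the route to the depsidone core is clearly shorter than the chosen one.
- Weak points: A3 has neither the chromanone nor the formyl group. Both would be installed by acid-mediated electrophilic chemistry on a triphenol lactone, with two formylation sites on ring A. The ortho-quinone can also be attacked at other positions or decompose.
- Comparison: the chosen plan is longer and spends steps on protection. What it offers in return is that each late step acts on one defined site.

**Alternative 3: acylketene annulation with late aromatisation of ring A.** Both carbon–oxygen bonds of the seven-membered ring are cut, and ring A is taken back to a cyclohexanedione. Forward, the tert-butyl keto ester A6 is heated with the catechol chromanone A7, then acid is added. Acylketene capture and enol ether condensation give the dihydro depsidone A5.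
- Merits: no aryl halide and no copper, and the seven-membered ring forms in one flask under non-basic conditions, which protects the ester better than the chosen key step does.
- Weak points: A7 has two free phenols, so capture and condensation can occur in either orientation. A5 must still be dehydrogenated, and the formyl group must be added afterwards with the same positional ambiguity as in alternative 2. The two stereocentres of A5 are irrelevant.
- Comparison: the step count could be lower. The chosen plan accepts a strained intermediate in exchange for selectivity enforced by the ring.

Key step: step 13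

## Route

Assumption on the chemistry: the target has no stereocentre; macrocycles 17 and 18 are conformationally chiral and are carried as racemates, which has no consequence.

Ring B positions use chromanone numbering (O-1, C-5 to C-8). Ring A positions use benzoate numbering.

Step 1
Reactants: 1 3-bromo-5-methoxytoluene
Product: 2 2-bromo-4-methoxy-6-methylbenzaldehyde
Conditions: Cl2CHOMe, TiCl4, CH2Cl2, 0 °C; aqueous work-up
Reagents that add atoms: dichloromethyl methyl ether, COC(Cl)Cl; water, O
Why: Rieche formylation (electrophilic aromatic substitution); the methoxy group directs the electrophile para, to the carbon between bromine and methyl, and hydrolysis gives the aldehyde; isomers from ortho attack should be minor and are removed at this stage.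

Step 2
Reactants: 2 2-bromo-4-methoxy-6-methylbenzaldehyde
Product: 3 2-(2-bromo-4-methoxy-6-methylphenyl)-1,3-dioxolane
Conditions: ethylene glycol, TsOH·H2O (cat.), toluene, reflux, Dean–Stark
Reagents that add atoms: ethylene glycol, OCCO
Why: Acid-catalysed acetalisation with azeotropic removal of water; the dioxolane withstands the amide base and, unlike an acid or ester, does not acidify the neighbouring aryl methyl group.

Step 3
Reactants: 3 2-(2-bromo-4-methoxy-6-methylphenyl)-1,3-dioxolane
Product: 5 2-bromo-3-(1,3-dioxolan-2-yl)-6-methoxy-4-methylbenzaldehyde, via aryllithium 4 (not isolated)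
Conditions: LiN(iPr)2 (commercial solution), THF, −78 °C; DMF, −78 to −40 °C; aq. NH4Cl
Reagents that add atoms: N,N-dimethylformamide, CN(C)C=O
Why: Directed ortho-metalation; the single ring hydrogen flanked by bromine and methoxy is the most acidic, the amide base does not exchange the bromine, and DMF traps 4 at low temperature before lithium bromide can be lost to an aryne.

Step 4
Reactants: 5 2-bromo-3-(1,3-dioxolan-2-yl)-6-methoxy-4-methylbenzaldehyde
Product: 7 2-bromo-3-(hydroxymethyl)-4-methoxy-6-methylbenzaldehyde, via dioxolane alcohol 6 (not isolated)
Conditions: NaBH4, MeOH/THF, 0 °C; then 2 M aq. HCl, THF, rt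
Reagents that add atoms: water, O
Why: Borohydride reduction of the free aldehyde followed by acid hydrolysis of the acetal in the same flask; the two carbons flanking bromine end at different oxidation levels, and their meta relationship excludes lactol formation.

Step 5
Reactants: 7 2-bromo-3-(hydroxymethyl)-4-methoxy-6-methylbenzaldehyde
Product: 8 2-bromo-3-(hydroxymethyl)-4-methoxy-6-methylbenzoic acid
Conditions: NaClO2, NaH2PO4, 2-methyl-2-butene, t-BuOH/H2O, rt
Reagents that add atoms: sodium chlorite, [Na+].[O-]Cl=O
Why: Pinnick oxidation; chlorous acid oxidises only the aldehyde, the benzylic alcohol is untouched, and the alkene scavenges hypochlorous acid so the ring is not chlorinated.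

Step 6
Reactants: 9 2,3-dimethoxy-5-methyl-1,4-benzoquinone (ubiquinone-0)
Product: 10 2,3-dimethoxy-5-methylbenzene-1,4-diol
Conditions: Na2S2O4, EtOAc/H2O, rt, under argon
Reagents that add atoms: none
Why: Dithionite reduction of a quinone to its hydroquinone; the product is used promptly because air re-oxidises it.

Step 7
Reactants: 10 2,3-dimethoxy-5-methylbenzene-1,4-diol; 11 3-methylbut-2-enoic acid
Product: 12 6-hydroxy-7,8-dimethoxy-2,2,5-trimethyl-2,3-dihydro-4H-chromen-4-one
Conditions: P2O5/MeSO3H (1:10 w/w), 70 °C
Reagents that add atoms: none
Why: One-flask chromanone synthesis from a phenol and 3-methylbut-2-enoic acid: Friedel–Crafts acylation at the only unsubstituted ring carbon, then oxa-Michael closure by the adjacent hydroxyl; the dehydrating medium favours the acylium pathway, and the hydroxyl between methyl and methoxy remains as the free 6-phenol.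

Step 8
Reactants: 8 2-bromo-3-(hydroxymethyl)-4-methoxy-6-methylbenzoic acid; 12 6-hydroxy-7,8-dimethoxy-2,2,5-trimethyl-2,3-dihydro-4H-chromen-4-one
Product: 14 7,8-dimethoxy-2,2,5-trimethyl-4-oxo-3,4-dihydro-2H-chromen-6-yl 2-bromo-3-(chloromethyl)-4-methoxy-6-methylbenzoate, via acid chloride 13 (not isolated)
Conditions: SOCl2, DMF (cat.), toluene, 70 °C, evaporate; then 12, NaH (1.0 equiv), THF, 0 °C to rt
Reagents that add atoms: thionyl chloride, ClS(Cl)=O
Why: Thionyl chloride converts the acid and the benzylic alcohol into chlorides at once; the sodium phenoxide of 12 is then acylated (esterification of a phenoxide by an aroyl chloride), which in THF at 0 °C should outrun alkylation by the doubly ortho-substituted benzylic chloride.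

Step 9
Reactants: 14 7,8-dimethoxy-2,2,5-trimethyl-4-oxo-3,4-dihydro-2H-chromen-6-yl 2-bromo-3-(chloromethyl)-4-methoxy-6-methylbenzoate
Product: 15 7,8-dihydroxy-2,2,5-trimethyl-4-oxo-3,4-dihydro-2H-chromen-6-yl 2-bromo-3-(chloromethyl)-4-methoxy-6-methylbenzoate
Conditions: BCl3 (5 equiv), CH2Cl2, −78 °C to rt; aq. NaHCO3
Reagents that add atoms: none
Why: Lewis-acid ether cleavage; BCl3 selectively removes methyl ethers flanked by two oxygen substituents, which applies to both ring B methoxyls, and leaves the isolated ring A methoxyl, the aryl ester and the benzylic chloride.

Step 10
Reactants: 15 7,8-dihydroxy-2,2,5-trimethyl-4-oxo-3,4-dihydro-2H-chromen-6-yl 2-bromo-3-(chloromethyl)-4-methoxy-6-methylbenzoate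
Product: 16 8-hydroxy-7-(methoxymethoxy)-2,2,5-trimethyl-4-oxo-3,4-dihydro-2H-chromen-6-yl 2-bromo-3-(chloromethyl)-4-methoxy-6-methylbenzoate
Conditions: MOMCl (1.05 equiv), iPr2NEt (1.1 equiv), CH2Cl2, 0 °C
Reagents that add atoms: chloromethyl methyl ether, COCCl
Why: Selective O-alkylation of the more acidic phenol of a catechol; the 7-hydroxyl is para to the chromanone carbonyl, so with one equivalent of amine base only its phenoxide reacts, as in 4-O-selective alkylation of 3,4-dihydroxyaryl ketones; the benzylic chloride is far less reactive than the chloromethyl ether under these conditions.

Step 11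
Reactants: 16 8-hydroxy-7-(methoxymethoxy)-2,2,5-trimethyl-4-oxo-3,4-dihydro-2H-chromen-6-yl 2-bromo-3-(chloromethyl)-4-methoxy-6-methylbenzoate
Product: 17 ten-membered bromo depside methoxymethyl ether (O-8 of the chromanone bonded to the ring A benzylic CH2 in place of chlorine; Br and the 7-OCH2OCH3 group intra-annular)
Conditions: Cs2CO3, NaI (cat.), DMF, 60 °C, slow addition to 2 mM
Reagents that add atoms: none
Why: Intramolecular Williamson etherification (10-exo-tet) under high dilution with in situ halide exchange; the only free phenol is O-8, and it cannot take the acyl group from O-6 because the two oxygens are meta to each other.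

Step 12
Reactants: 17 ten-membered bromo depside methoxymethyl ether
Product: 18 ten-membered bromo depside with free 7-hydroxyl
Conditions: HCl (2 M in MeOH), THF, rt to 40 °C
Reagents that add atoms: none
Why: Acid-catalysed cleavage of an aryl methoxymethyl ether, easy here because the departing phenol is para to a ketone; the hindered ester, the aryl bromide and the benzyl aryl ether on its ester-deactivated ring should tolerate dilute methanolic acid.

Step 13
Reactants: 18 ten-membered bromo depside with free 7-hydroxyl
Product: 19 tether-bridged depsidone (seven-membered lactone fused to a seven-membered dioxepine)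
Conditions: CuI (20 mol %), N,N-dimethylglycine hydrochloride (40 mol %), Cs2CO3 (3 equiv), 1,4-dioxane, 90 °C, 5 mM
Reagents that add atoms: none
Why: Intramolecular Ullmann diaryl ether synthesis; the closest known reaction type is the copper-catalysed, amino-acid-promoted coupling of a phenol with an aryl bromide used for macrocyclic diaryl ethers and depsidones. Cs2CO3 deprotonates the only phenol of 18 (O-7), the phenoxide binds monovalent copper carrying N,N-dimethylglycinate, oxidative addition of the ring A C–Br bond gives a trivalent copper aryl phenoxide, and reductive elimination forms the ring A carbon–oxygen bond. The bond forms transannularly across the ten-membered ring, so it closes two rings at once: the seven-membered lactone of the target and a seven-membered dioxepine holding the OCH2 tether. In 18 the bromine-bearing and oxygen-bearing carbons are the two intra-annular positions of a dioxa analogue of [2.2]metacyclophane and are held close together, a preorganisation the open depside lacks. No stereocentre is formed. The selectivity needed is site selectivity and survival of the ester: there is one phenol and one C–Br, the bromide is activated by the ortho ester, the di-ortho-substituted benzoate resists carbonate, and acyl shift to O-7 cannot occur because O-7 is consumed.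

Step 14
Reactants: 19 tether-bridged depsidone
Product: 20 ring A methyl ether of the target (formyl and methoxy on ring A, free 8-hydroxyl on ring B)
Conditions: DDQ (1.5 equiv), CH2Cl2/H2O (10:1), rt to 40 °C
Reagents that add atoms: water, O
Why: DDQ oxidative cleavage of an electron-rich benzyl ether; hydride abstraction occurs at the methylene flanked by an ortho methoxy and an ortho aryloxy group, water captures the cation, and loss of the ring B phenol leaves the formyl group; the aryl methyl groups and the ketone α-methylene lack comparable stabilisation.

Step 15
Reactants: 20 ring A methyl ether of the target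
Product: 21 target depsidone CNP0271978.0
Conditions: BCl3, CH2Cl2, −78 to 0 °C; aq. work-up
Reagents that add atoms: none
Why: Chelation-controlled demethylation; BCl3 bound to the formyl oxygen delivers chloride to the ortho methyl ether only, and the lactone, diaryl ether and chromanone are stable at this temperature.

## Compound list

1 | 3-bromo-5-methoxytoluene | COc1cc(C)cc(Br)c1 | starting material
2 | 2-bromo-4-methoxy-6-methylbenzaldehyde | COc1cc(C)c(C=O)c(Br)c1 | intermediate
3 | 2-(2-bromo-4-methoxy-6-methylphenyl)-1,3-dioxolane | COc1cc(C)c(C2OCCO2)c(Br)c1 | intermediate
4 | [2-bromo-3-(1,3-dioxolan-2-yl)-6-methoxy-4-methylphenyl]lithium | [Li]c1c(OC)cc(C)c(C2OCCO2)c1Br | intermediate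
5 | 2-bromo-3-(1,3-dioxolan-2-yl)-6-methoxy-4-methylbenzaldehyde | COc1cc(C)c(C2OCCO2)c(Br)c1C=O | intermediate
6 | [2-bromo-3-(1,3-dioxolan-2-yl)-6-methoxy-4-methylphenyl]methanol | COc1cc(C)c(C2OCCO2)c(Br)c1CO | intermediate
7 | 2-bromo-3-(hydroxymethyl)-4-methoxy-6-methylbenzaldehyde | COc1cc(C)c(C=O)c(Br)c1CO | intermediate
8 | 2-bromo-3-(hydroxymethyl)-4-methoxy-6-methylbenzoic acid | COc1cc(C)c(C(=O)O)c(Br)c1CO | intermediate
9 | 2,3-dimethoxy-5-methyl-1,4-benzoquinone (ubiquinone-0) | COC1=C(OC)C(=O)C(C)=CC1=O | starting material
10 | 2,3-dimethoxy-5-methylbenzene-1,4-diol | COc1c(OC)c(O)c(C)cc1O | intermediate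
11 | 3-methylbut-2-enoic acid | CC(C)=CC(=O)O | starting material
12 | 6-hydroxy-7,8-dimethoxy-2,2,5-trimethyl-2,3-dihydro-4H-chromen-4-one | Cc1c(O)c(OC)c(OC)c2OC(C)(C)CC(=O)c12 | intermediate
13 | 2-bromo-3-(chloromethyl)-4-methoxy-6-methylbenzoyl chloride | COc1cc(C)c(C(Cl)=O)c(Br)c1CCl | intermediate
14 | 7,8-dimethoxy-2,2,5-trimethyl-4-oxo-3,4-dihydro-2H-chromen-6-yl 2-bromo-3-(chloromethyl)-4-methoxy-6-methylbenzoate | COc1cc(C)c(C(=O)Oc2c(C)c3C(=O)CC(C)(C)Oc3c(OC)c2OC)c(Br)c1CCl | intermediate
15 | 7,8-dihydroxy-2,2,5-trimethyl-4-oxo-3,4-dihydro-2H-chromen-6-yl 2-bromo-3-(chloromethyl)-4-methoxy-6-methylbenzoate | COc1cc(C)c(C(=O)Oc2c(C)c3C(=O)CC(C)(C)Oc3c(O)c2O)c(Br)c1CCl | intermediate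
16 | 8-hydroxy-7-(methoxymethoxy)-2,2,5-trimethyl-4-oxo-3,4-dihydro-2H-chromen-6-yl 2-bromo-3-(chloromethyl)-4-methoxy-6-methylbenzoate | COc1cc(C)c(C(=O)Oc2c(C)c3C(=O)CC(C)(C)Oc3c(O)c2OCOC)c(Br)c1CCl | intermediate
17 | ten-membered bromo depside, 7-O-methoxymethyl ether (ester from the ring A carbonyl to O-6, benzylic ether from the ring A CH2 to O-8) | Cc1cc(OC)c2c(Br)c1C(=O)Oc1c(C)c3c(c(c1OCOC)OC2)OC(C)(C)CC3=O | intermediate
18 | ten-membered bromo depside with free 7-hydroxyl | Cc1cc(OC)c2c(Br)c1C(=O)Oc1c(C)c3c(c(c1O)OC2)OC(C)(C)CC3=O | intermediate
19 | tether-bridged depsidone (lactone ring fused to a dioxepine through the diaryl ether) | Cc1cc(OC)c2c3c1C(=O)Oc1c(C)c4c(c(c1O3)OC2)OC(C)(C)CC4=O | intermediate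
20 | ring A methyl ether of the target (3-formyl-4-methoxy ring A, 8-hydroxy ring B) | Cc1cc(OC)c(C=O)c2c1C(=O)Oc1c(C)c3c(c(O)c1O2)OC(C)(C)CC3=O | intermediate
21 | CNP0271978.0 (3-formyl-4-hydroxy ring A, 8-hydroxy ring B depsidone) | Cc1cc(O)c(C=O)c2c1C(=O)Oc1c(C)c3c(c(O)c1O2)OC(C)(C)CC3=O | target

## Step count and least certain steps

Total: 15 steps. Longest linear sequence: 13 steps (steps 1–5 and 8–15). The ring B branch (steps 6 and 7) joins at step 8.

**Step 13 (key step).** Oxidative addition at the shielded intra-annular C–Br bond may be slow. Base-mediated opening of the aryl ester or protodebromination could then overtake the coupling. Fallback: set out from 17 and cleave the tether before forming the diaryl ether. DDQ in wet CH2Cl2 should convert 17 into the open formyl bromo depside methoxymethyl ether F1. Methanolic HCl then frees the catechol aldehyde F2. In F2 the bromide is flanked by a formyl group and an ester, so K2CO3 in DMF should close the seven-membered ring by nucleophilic aromatic substitution from the 7-phenoxide. This returns to the route at 20.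

**Step 11.** Closure of a ten-membered ring with two intra-annular substituents is strained. Intermolecular alkylation to dimers and oligomers may prevail even at high dilution. Fallback: set out from 15 and reverse the order of the two ring closures. CuI, N,N-dimethylglycine and Cs2CO3 in dilute dioxane should first couple the 7-phenoxide with the bromide of the open depside, giving the chloromethyl depsidone F3. Its 8-phenoxide then displaces chloride in an unstrained seven-membered ring closure. This returns to the route at 19.

**Step 14.** The ester on ring A lowers the hydride-donor ability of the benzylic ether, so oxidation may stall. Forcing it may oxidise the liberated ring B phenol further. Fallback: set out from 19 and use radical chemistry. N-bromosuccinimide with a radical initiator in PhCF3 should brominate the OCH2 carbon, the weakest C–H bond, to the α-bromo ether F6. Aqueous THF hydrolyses F6 to formyl group and phenol, returning at 20.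

**Step 9.** Cleavage may stop after one ring B methyl ether, expected at O-8, or prolonged exposure may begin to remove the ring A methyl ether. Fallback: set out from 14, accept the mono-cleavage, and move the second demethylation to a later, nucleophilic step. Limited BCl3 at low temperature should give the 8-phenol F4. Cs2CO3 with NaI under high dilution cyclises F4 to the 7-methoxy macrocycle F5. LiCl in hot DMF then removes the methyl ether para to the ketone, returning at 18.

**Step 7.** In strong acid the protonated unsaturated acid can alkylate the hydroquinone at carbon through its tertiary cationic centre, which would lead to lactonisation in place of acylation. Fallback: set out from 10 and build the pyranone in two stages. Acetic anhydride with BF3·OEt2 should acetylate the free ring carbon to give the hydroxyacetophenone F7. Condensation of F7 with acetone and pyrrolidine (Kabbe chromanone synthesis) returns to the route at 12.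

## Further compounds

F1 | step 13 | 8-hydroxy-7-(methoxymethoxy)-2,2,5-trimethyl-4-oxo-3,4-dihydro-2H-chromen-6-yl 2-bromo-3-formyl-4-methoxy-6-methylbenzoate | COc1cc(C)c(C(=O)Oc2c(C)c3C(=O)CC(C)(C)Oc3c(O)c2OCOC)c(Br)c1C=O
F2 | step 13 | 7,8-dihydroxy-2,2,5-trimethyl-4-oxo-3,4-dihydro-2H-chromen-6-yl 2-bromo-3-formyl-4-methoxy-6-methylbenzoate | COc1cc(C)c(C(=O)Oc2c(C)c3C(=O)CC(C)(C)Oc3c(O)c2O)c(Br)c1C=O
F3 | step 11 | chloromethyl depsidone (ring A 3-chloromethyl-4-methoxy, ring B free 8-hydroxyl) | Cc1cc(OC)c(CCl)c2c1C(=O)Oc1c(C)c3c(c(O)c1O2)OC(C)(C)CC3=O
F4 | step 9 | 8-hydroxy-7-methoxy-2,2,5-trimethyl-4-oxo-3,4-dihydro-2H-chromen-6-yl 2-bromo-3-(chloromethyl)-4-methoxy-6-methylbenzoate | COc1cc(C)c(C(=O)Oc2c(C)c3C(=O)CC(C)(C)Oc3c(O)c2OC)c(Br)c1CCl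
F5 | step 9 | ten-membered bromo depside, 7-O-methyl ether | Cc1cc(OC)c2c(Br)c1C(=O)Oc1c(C)c3c(c(c1OC)OC2)OC(C)(C)CC3=O
F6 | step 14 | tether-bridged depsidone brominated at the OCH carbon (racemic) | Cc1cc(OC)c2c3c1C(=O)Oc1c(C)c4c(c(c1O3)OC2Br)OC(C)(C)CC4=O
F7 | step 7 | 1-(2,5-dihydroxy-3,4-dimethoxy-6-methylphenyl)ethan-1-one | COc1c(OC)c(O)c(C)c(C(C)=O)c1O
A1 | alternative 1 | methyl 2-(2,5-dihydroxy-6-methoxy-3-methylphenoxy)-4-methoxy-6-methylbenzoate | COC(=O)c1c(C)cc(OC)cc1Oc1c(O)c(C)cc(O)c1OC
A2 | alternative 1 | methyl 2-{[3-hydroxy-2-methoxy-4-oxo-3-((E)-prop-1-en-1-yl)cyclobut-1-en-1-yl]oxy}-4-methoxy-6-methylbenzoate (racemic) | COC(=O)c1c(C)cc(OC)cc1OC1=C(OC)C(O)(/C=C/C)C1=O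
A3 | alternative 2 | 3,6,7-trihydroxy-1,9-dimethyldibenzo[b,e][1,4]dioxepin-11-one | Cc1cc(O)cc2c1C(=O)Oc1c(C)cc(O)c(O)c1O2
A4 | alternative 2 | 2-(2,3-dihydroxy-5-methylphenoxy)-4-hydroxy-6-methylbenzoic acid | Cc1cc(O)cc(Oc2cc(C)cc(O)c2O)c1C(=O)O
A5 | alternative 3 | racemic dihydro depsidone with ring A as a 3-aryloxycyclohex-2-enone | C[C@@H]1CC(=O)C=C2Oc3c(OC)c4OC(C)(C)CC(=O)c4c(C)c3OC(=O)[C@@H]12
A6 | alternative 3 | tert-butyl 2-methyl-4,6-dioxocyclohexane-1-carboxylate (racemic, mixture of diastereomers) | CC1CC(=O)CC(=O)C1C(=O)OC(C)(C)C
A7 | alternative 3 | 6,7-dihydroxy-8-methoxy-2,2,5-trimethyl-2,3-dihydro-4H-chromen-4-one | Cc1c(O)c(O)c(OC)c2OC(C)(C)CC(=O)c12
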